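**Plan**
1. Daucane labels are used throughout: C1 (quaternary, methyl), C2, C3, C4 (carbinol, isopropyl), C5 (ring-fusion CH), C6 (aroyloxy), C7=C8 (methyl on C8), C9 (acetoxy), C10; ring B is the cyclopentane; α is the face of H-5.
2. Retrosynthesis: cut both esters and the C4–isopropyl bond, return C9 to a ketone and C7=C8 to a single bond, then cut C5–C1 and C9–C10 while re-forming C5–C9 (retro-de Mayo), and finally cut C5–C4 (aldol) and C8–CH3.
3. Enabling feature: the oxygen-bearing carbons C4 and C9 are 1,5-related through C5–C1–C10, so the seven-membered ring and ring B are the de Mayo product of a 2-acylcyclopentanone (ring C5–C6–C7–C8–C9) whose acyl chain ends in the C1=C10 alkene.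
4. Forward: the silyloxycyclopentenone is methylated and acylated by aldol/oxidation; one photochemical step then forms ring B, the quaternary C1 and the cycloheptanone by two-carbon ring expansion; isopropyl addition, dehydrogenation, reduction and two acylations finish.
5. Stereochemistry: C6 comes from commercial (R)-1 and directs C1 (alkene adds anti to the silyloxy group); C5 by equilibration to the trans ring fusion; C4 by attack anti to the C1 methyl; C9 by α-face hydride delivery, then Mitsunobu inversion.

Key step: step 7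

Remark on the chemistry: 1 and 18 are taken as commercial; C8 (in 9–13) and the side-chain carbinol carbon (in 8 and 9) are carried as epimer mixtures and left undefined in the SMILES, because both become sp2 later (steps 9 and 6); TBS = tert-butyldimethylsilyl.

Step 1
Reactants: 1 (R)-4-(tert-butyldimethylsilyloxy)cyclopent-2-en-1-one
Product: 2 (R)-4-(tert-butyldimethylsilyloxy)-2-iodocyclopent-2-en-1-one
Conditions: I2, pyridine/CH2Cl2, 0 → 23 °C
Reagents that add atoms: iodine, [I][I]
Why: α-Iodination of a cyclic enone by pyridine-mediated addition–iodination–elimination is standard for 4-silyloxycyclopentenones and does not touch the C6 stereocenter.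

Step 2
Reactants: 2 (R)-4-(tert-butyldimethylsilyloxy)-2-iodocyclopent-2-en-1-one
Product: 3 (R)-4-(tert-butyldimethylsilyloxy)-2-methylcyclopent-2-en-1-one
Conditions: SnMe4, Pd2(dba)3 (cat.), AsPh3, NMP, 60 °C
Reagents that add atoms: tetramethyltin, C[Sn](C)(C)C
Why: Stille cross-coupling of the α-iodoenone under base-free conditions installs the C8 methyl group without β-elimination of the silyloxy group.

Step 3
Reactants: 4 2-methylprop-2-en-1-ol; 5 ethyl vinyl ether
Product: 7 4-methylpent-4-enal, via 2-methylallyl vinyl ether 6 (not isolated)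
Conditions: Hg(OAc)2 (cat.), 5 (excess), reflux; then 190 °C, sealed tube
Reagents that add atoms: none
Why: Transvinylation gives the allyl vinyl ether, whose Claisen rearrangement on heating delivers the γ,δ-unsaturated aldehyde; no stereocenter is formed.

Step 4
Reactants: 3 (R)-4-(tert-butyldimethylsilyloxy)-2-methylcyclopent-2-en-1-one; 7 4-methylpent-4-enal
Product: 8 4,5-trans aldol adduct 4-(TBS-oxy)-5-(1-hydroxy-4-methylpent-4-enyl)-2-methylcyclopent-2-en-1-one
Conditions: LiN(i-Pr)2, THF, −78 °C; then 7, −78 °C; aq. NH4Cl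
Reagents that add atoms: none
Why: Kinetic α'-deprotonation of the enone (kept at −78 °C so that silanolate is not expelled) and aldol addition form the C5–C4 bond anti to the neighbouring silyloxy group; the carbinol center is an epimer mixture that is removed in step 6.

Step 5
Reactants: 8 4,5-trans aldol adduct
Product: 9 3-(TBS-oxy)-2-(1-hydroxy-4-methylpent-4-enyl)-5-methylcyclopentan-1-one
Conditions: [(Ph3P)CuH]6 (0.4 equiv), benzene, H2O (2 equiv), 23 °C
Reagents that add atoms: none
Why: Copper hydride conjugate reduction is chemoselective for the enone C=C over the isolated 1,1-disubstituted alkene and the ketone; C8 forms as an epimer mixture that is erased in step 9.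

Step 6
Reactants: 9 3-(TBS-oxy)-2-(1-hydroxy-4-methylpent-4-enyl)-5-methylcyclopentan-1-one
Product: 10 3-(TBS-oxy)-5-methyl-2-(4-methylpent-4-enoyl)cyclopentan-1-one (enolised β-diketone)
Conditions: Dess–Martin periodinane, NaHCO3, CH2Cl2, 0 → 23 °C
Reagents that add atoms: none
Why: Dess–Martin oxidation of the β-hydroxy ketone under buffered, non-basic conditions gives the enolised β-diketone without eliminating the β-silyloxy group.

Step 7
Reactants: 10 3-(TBS-oxy)-5-methyl-2-(4-methylpent-4-enoyl)cyclopentan-1-one
Product: 12 trans-fused 6α-(TBS-oxy)-1,8-dimethylbicyclo[5.3.0]decane-4,9-dione, via cyclobutanol photoadduct 11 (not isolated)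
Conditions: hν (350 nm, Pyrex), cyclohexane (0.005 M), Ar, 20 °C; then Et3N (0.5 equiv), CH2Cl2, 23 °C
Reagents that add atoms: none
Why: Mechanism (de Mayo reaction): excitation of the chelated ring enol of 10 (C9(OH)=C5–C4=O) leads to intramolecular [2+2] photocycloaddition with the tethered C1=C10 alkene, and the cyclobutanol 11 so formed is a β-hydroxy ketone that opens by retro-aldol cleavage of the C5–C9 bond, so that C10 and C1 end up inserted into the former cyclopentanone ring (five- to seven-membered ring expansion). The closest known reaction type is the intramolecular de Mayo reaction of 2-(alk-4-enoyl)cycloalkanones, which gives fused bicyclic 1,5-diketones. Ring B closes first by 5-exo bonding of C5 to C1 (three-atom tether, a 1,6-diene, rule of five), the cyclobutane closes by C9–C10 coupling of the resulting 1,4-biradical, and the seven-membered ring is not closed but unveiled by fragmentation of the bond shared by the four- and five-membered rings. The quaternary center C1 is controlled by the C6 stereocenter, because the alkene adds to the enol face anti to the bulky silyloxy group on the carbon next to C5, which puts the C1 methyl trans to the C6 oxygen. C5 is controlled thermodynamically on amine-mediated ketonisation of the released enol, the trans ring fusion leaving the C4 carbonyl carbon and the C6 silyl ether both equatorial on the seven-membered ring, while C8 stays an inconsequential epimer mixture. The step needs regioselectivity (fused and not crossed adduct, ring enol and not exocyclic enol) and facial selectivity, which the tether length, the cyclic chelated enol and the C6 substituent are expected to secure.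

Step 8
Reactants: 12 trans-fused 6α-(TBS-oxy)-1,8-dimethylbicyclo[5.3.0]decane-4,9-dione
Product: 13 6α-(TBS-oxy)-4β-hydroxydaucan-9-one
Conditions: i-PrMgCl (1.2 equiv), CeCl3 (anhydrous, 1.5 equiv), THF, −78 °C
Reagents that add atoms: isopropylmagnesium chloride, CC(C)[Mg]Cl
Why: Organocerium 1,2-addition is non-basic (no enolisation or β-elimination); the cyclopentanone C4 should react before the α-branched cycloheptanone C9, and attack from the α face, anti to the C1 methyl and to C6, sets the 4β-hydroxy-4α-isopropyl center.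

Step 9
Reactants: 13 6α-(TBS-oxy)-4β-hydroxydaucan-9-one
Product: 14 6α-(TBS-oxy)-4β-hydroxydauc-7-en-9-one
Conditions: 2-iodoxybenzoic acid (IBX, 2 equiv), DMSO/fluorobenzene, 65 °C
Reagents that add atoms: none
Why: IBX dehydrogenation of the ketone through its enol can only give the C7=C8 enone, because the other α-carbon (C10) adjoins the quaternary C1 and has no β-hydrogen; the C8 stereocenter is removed.

Step 10
Reactants: 14 6α-(TBS-oxy)-4β-hydroxydauc-7-en-9-one
Product: 15 6α-(TBS-oxy)dauc-7-ene-4β,9β-diol
Conditions: NaBH4, CeCl3·7H2O, MeOH, −40 °C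
Reagents that add atoms: none
Why: Luche 1,2-reduction should deliver hydride to C9 from the α face, anti to the pseudo-axial C1 methyl (1,3 to the carbonyl), giving the 9β-alcohol.

Step 11
Reactants: 15 6α-(TBS-oxy)dauc-7-ene-4β,9β-diol
Product: 16 9α-acetoxy-6α-(TBS-oxy)dauc-7-en-4β-ol
Conditions: AcOH, PPh3, DIAD, toluene, 0 → 23 °C
Reagents that add atoms: acetic acid, CC(=O)O
Why: Mitsunobu esterification of the secondary allylic alcohol proceeds with SN2 inversion and installs the 9α-acetate directly; the tertiary C4 hydroxyl does not react.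

Step 12
Reactants: 16 9α-acetoxy-6α-(TBS-oxy)dauc-7-en-4β-ol
Product: 17 9α-acetoxydauc-7-ene-4β,6α-diol
Conditions: HF·pyridine, pyridine, THF, 0 → 23 °C
Reagents that add atoms: none
Why: Buffered fluoride desilylation frees the hindered C6 hydroxyl without touching the allylic acetate or the tertiary alcohol.

Step 13
Reactants: 17 9α-acetoxydauc-7-ene-4β,6α-diol; 18 4-acetoxybenzoyl chloride
Product: 19 9α-acetoxy-6α-(4-acetoxybenzoyloxy)dauc-7-en-4β-ol
Conditions: DMAP, Et3N, CH2Cl2, 0 → 40 °C
Reagents that add atoms: none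
Why: DMAP-catalysed acylation (acylpyridinium transfer) esterifies the secondary C6 hydroxyl with retention while the tertiary C4 hydroxyl stays free.

Step 14
Reactants: 19 9α-acetoxy-6α-(4-acetoxybenzoyloxy)dauc-7-en-4β-ol
Product: 20 9α-acetoxy-6α-(4-hydroxybenzoyloxy)dauc-7-en-4β-ol (target)
Conditions: pyrrolidine (1.5 equiv), CH2Cl2, 0 °C
Reagents that add atoms: none
Why: Chemoselective aminolysis removes only the aryl acetate, which is far more electrophilic than the alkyl acetate and the alkyl benzoate.

**Compound list**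
1 | (R)-4-(tert-butyldimethylsilyloxy)cyclopent-2-en-1-one | O=C1C=C[C@H](O[Si](C)(C)C(C)(C)C)C1 | starting material
2 | (R)-4-(tert-butyldimethylsilyloxy)-2-iodocyclopent-2-en-1-one | O=C1C(I)=C[C@H](O[Si](C)(C)C(C)(C)C)C1 | intermediate
3 | (R)-4-(tert-butyldimethylsilyloxy)-2-methylcyclopent-2-en-1-one | O=C1C(C)=C[C@H](O[Si](C)(C)C(C)(C)C)C1 | intermediate
4 | 2-methylprop-2-en-1-ol | OCC(C)=C | starting material
5 | ethyl vinyl ether | CCOC=C | starting material
6 | 2-methylallyl vinyl ether | C=COCC(C)=C | intermediate (not isolated)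
7 | 4-methylpent-4-enal | O=CCCC(C)=C | intermediate
8 | 4-(TBS-oxy)-5-(1-hydroxy-4-methylpent-4-enyl)-2-methylcyclopent-2-en-1-one, 4,5-trans, silyloxy carbon as in 3, carbinol epimers | O=C1C(C)=C[C@H](O[Si](C)(C)C(C)(C)C)[C@H]1C(O)CCC(C)=C | intermediate
9 | 3-(TBS-oxy)-2-(1-hydroxy-4-methylpent-4-enyl)-5-methylcyclopentan-1-one, 2,3-trans, epimers at the carbinol and at the methyl-bearing carbon | O=C1C(C)C[C@H](O[Si](C)(C)C(C)(C)C)[C@H]1C(O)CCC(C)=C | intermediate
10 | 3-(TBS-oxy)-5-methyl-2-(4-methylpent-4-enoyl)cyclopentan-1-one, drawn as the ring-enol tautomer | O=C(CCC(C)=C)C1=C(O)C(C)C[C@@H]1O[Si](C)(C)C(C)(C)C | intermediate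
11 | tricyclic cyclobutanol photoadduct (cyclobutane C9–C10–C1–C5 cis-fused to ring B and, on the opposite face, to the cyclopentane; silyloxy group anti to the cyclobutane) | O[C@@]12C[C@@]3(C)CCC(=O)[C@]31[C@@H](O[Si](C)(C)C(C)(C)C)CC2C | intermediate (not isolated)
12 | trans-fused 6α-(TBS-oxy)-1,8-dimethylbicyclo[5.3.0]decane-4,9-dione (daucane labels; 1β-methyl, 5α-H, C8 epimers) | O=C1C[C@@]2(C)CCC(=O)[C@@H]2[C@@H](O[Si](C)(C)C(C)(C)C)CC1C | intermediate
13 | 6α-(TBS-oxy)-4β-hydroxydaucan-9-one (4α-isopropyl, 5α-H, C8 epimers) | O=C1C[C@@]2(C)CC[C@@](O)(C(C)C)[C@@H]2[C@@H](O[Si](C)(C)C(C)(C)C)CC1C | intermediate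
14 | 6α-(TBS-oxy)-4β-hydroxydauc-7-en-9-one | O=C1C[C@@]2(C)CC[C@@](O)(C(C)C)[C@@H]2[C@@H](O[Si](C)(C)C(C)(C)C)C=C1C | intermediate
15 | 6α-(TBS-oxy)dauc-7-ene-4β,9β-diol | O[C@@H]1C[C@@]2(C)CC[C@@](O)(C(C)C)[C@@H]2[C@@H](O[Si](C)(C)C(C)(C)C)C=C1C | intermediate
16 | 9α-acetoxy-6α-(TBS-oxy)dauc-7-en-4β-ol | CC(=O)O[C@H]1C[C@@]2(C)CC[C@@](O)(C(C)C)[C@@H]2[C@@H](O[Si](C)(C)C(C)(C)C)C=C1C | intermediate
17 | 9α-acetoxydauc-7-ene-4β,6α-diol | CC(=O)O[C@H]1C[C@@]2(C)CC[C@@](O)(C(C)C)[C@@H]2[C@@H](O)C=C1C | intermediate
18 | 4-acetoxybenzoyl chloride | CC(=O)Oc1ccc(cc1)C(Cl)=O | starting material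
19 | 9α-acetoxy-6α-(4-acetoxybenzoyloxy)dauc-7-en-4β-ol | CC(=O)O[C@H]1C[C@@]2(C)CC[C@@](O)(C(C)C)[C@@H]2[C@@H](OC(=O)c2ccc(OC(C)=O)cc2)C=C1C | intermediate
20 | 9α-acetoxy-6α-(4-hydroxybenzoyloxy)dauc-7-en-4β-ol, (1R,4R,5S,6S,9S) in daucane labels | CC(=O)O[C@H]1C[C@@]2(C)CC[C@@](O)(C(C)C)[C@@H]2[C@@H](OC(=O)c2ccc(O)cc2)C=C1C | target

**Step count**
Total: 14 steps. Longest linear sequence: 13 steps (1 → 20 through steps 1, 2 and 4–14); step 3 is a one-step side branch.

**Steps most likely to fail**

1. Step 7. The cycloaddition may run through the exocyclic enol tautomer, giving crossed closure and a diketone that is not ring-expanded, or the β-silyloxy diketone may lose silanol on excitation or handling. The fallback sets out from 10 and returns at 12. O-Acylation of the ring enol with benzyl chloroformate and pyridine gives the benzyl enol carbonate F1, in which only the ring C9=C5 double bond is conjugated with the C4 carbonyl. Irradiation at 350 nm gives the isolable cyclobutyl benzyl carbonate F2. Hydrogenolysis (H2, Pd/C, EtOAc) removes the benzyloxycarbonyl group, and the liberated cyclobutanol fragments by retro-aldol cleavage to 12.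

2. Step 8. The organocerium reagent may add competitively to the C9 ketone, or attack the β face if the ring fusion of 12 does not settle trans; the trans preference in step 7 is the least secure stereochemical claim of the route. The fallback sets out from 12 and returns at 13.
   - DBU-induced E1cB loss of silanol gives the enedione F3 with C5 sp2.
   - Ethylene glycol/PPTS ketalises only the saturated C9 ketone to the dioxolane F4.
   - i-PrMgCl/CeCl3 then adds to the only free carbonyl, anti to the C1 methyl, to give the tertiary allylic alcohol F5.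
   - Hydroboration–oxidation (BH3·THF, then H2O2/NaOH) gives the C6 alcohol F6.
   - Dess–Martin oxidation and brief K2CO3/MeOH give the C6 ketone F7; its C5 should epimerise to the trans ring fusion because C6 then lies cis to the small C4 hydroxyl and not to the isopropyl group.
   - Hydroxyl-directed reduction with Me4NBH(OAc)3 delivers hydride from the C4 oxygen on the β face and gives the 6α-alcohol F8.
   - TBSOTf/2,6-lutidine gives the silyl ether F9, and PPTS in wet acetone removes the dioxolane to give 13.

3. Step 11. The allylic oxyphosphonium ion may undergo SN2′ attack or elimination to the diene, or hydride delivery in step 10 may come from the unexpected face. The fallback sets out from 14 and returns at 16. Reagent-controlled Corey–Bakshi–Shibata reduction with (R)-2-methyl-CBS-oxazaborolidine and catecholborane (the trisubstituted alkene carbon acting as the large group) gives the 9α-alcohol F10. Acetylation with retention (Ac2O, DMAP, pyridine) then gives 16.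

**Further compounds**
F1 | step 7 | benzyl enol carbonate of 10 (ring enol O-acylated) | O=C(CCC(C)=C)C1=C(OC(=O)OCc2ccccc2)C(C)C[C@@H]1O[Si](C)(C)C(C)(C)C
F2 | step 7 | cyclobutyl benzyl carbonate photoadduct | O=C(OCc1ccccc1)O[C@@]12C[C@@]3(C)CCC(=O)[C@]31[C@@H](O[Si](C)(C)C(C)(C)C)CC2C
F3 | step 8 | 1,8-dimethylbicyclo[5.3.0]dec-5-ene-4,9-dione (daucane labels) | O=C1C[C@@]2(C)CCC(=O)C2=CCC1C
F4 | step 8 | C9 ethylene ketal of F3 | O1CCOC12C[C@@]3(C)CCC(=O)C3=CCC2C
F5 | step 8 | 4β-hydroxy-4α-isopropyl C5=C6 alkene, C9 ketal | O1CCOC12C[C@@]3(C)CC[C@@](O)(C(C)C)C3=CCC2C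
F6 | step 8 | C6 alcohol from hydroboration (epimers at C5 and C6), C9 ketal | O1CCOC12C[C@@]3(C)CC[C@@](O)(C(C)C)C3C(O)CC2C
F7 | step 8 | trans-fused 4β-hydroxy C6 ketone, C9 ketal | O1CCOC12C[C@@]3(C)CC[C@@](O)(C(C)C)[C@@H]3C(=O)CC2C
F8 | step 8 | 4β,6α-diol, C9 ketal | O1CCOC12C[C@@]3(C)CC[C@@](O)(C(C)C)[C@@H]3[C@@H](O)CC2C
F9 | step 8 | 6α-(TBS-oxy)-4β-ol, C9 ketal | O1CCOC12C[C@@]3(C)CC[C@@](O)(C(C)C)[C@@H]3[C@@H](O[Si](C)(C)C(C)(C)C)CC2C
F10 | step 11 | 6α-(TBS-oxy)dauc-7-ene-4β,9α-diol | O[C@H]1C[C@@]2(C)CC[C@@](O)(C(C)C)[C@@H]2[C@@H](O[Si](C)(C)C(C)(C)C)C=C1C
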